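**Retrosynthetic overview**

1. Target 21 ⇐ nonabenzyl ether 20 (global hydrogenolysis) ⇐ lactol 18 + catechol dibenzyl ether 19: the flavan B ring is attached last at C2 by Friedel–Crafts C-arylation, cis to the C3 oxygen.
2. 18 ⇐ lactone 17 ⇐ ester 16: key disconnection C3–C4 of flavan ring C, made at the 3,4-dihydrocoumarin level by enantioselective intramolecular 1,6-addition of a glycolate ester enolate to a para-quinone methide.
3. Enabling feature: flavan C4 is doubly benzylic and sits on C5 of flavonol ring A, para to the flavonol C8 hydroxyl, so C4 can be the exocyclic carbon of a para-quinone methide of that ring. C3 bears an oxygen and neighbours C2, which can be held at the ester level on O1 of flavan ring A, making C3 an enolisable glycolate carbon within six-ring reach of C4.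
4. 16 ⇐ quinone methide 14 + benzyloxyacetyl chloride 15; 14 ⇐ 8-hydroxyflavonol 8 + salicylaldehyde 11 (Mannich-type condensation at flavonol C5).
5. 8 ⇐ gallacetophenone 1 + aldehyde 4 (Claisen–Schmidt, Algar–Flynn–Oyamada). Ring order: flavonol pyranone ring (step 4), then flavan ring C (step 12); all benzene rings are bought.

Key step: step 12

Assumption: the geometry of the exocyclic C=C bond in quinone methides 13, 14 and 16 and the configuration of the benzylic carbon of 12 are left undefined, because this carbon is planar when C4 is set in step 12.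

**Route**

Step 1
Reactants: 1 1-(2,3,4-trihydroxyphenyl)ethan-1-one (gallacetophenone)
Product: 2 1-[4-(benzyloxy)-2,3-dihydroxyphenyl]ethan-1-one
Conditions: BnBr (1.05 equiv), K2CO3 (1.0 equiv), DMF, 25 °C
Reagents that add atoms: benzyl bromide, BrCc1ccccc1
Why: Williamson etherification, in which the 4-OH para to the acetyl group is the most acidic, non-chelated phenol and should be alkylated selectively by one equivalent of benzyl bromide; no stereocentre is formed.

Step 2
Reactants: 2 1-[4-(benzyloxy)-2,3-dihydroxyphenyl]ethan-1-one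
Product: 3 1-[4-(benzyloxy)-2-hydroxy-3-(methoxymethoxy)phenyl]ethan-1-one
Conditions: MOMCl, K2CO3, acetone, 25 °C
Reagents that add atoms: chloromethyl methyl ether, COCCl
Why: Williamson-type O-alkylation in which the 3-OH reacts while the 2-OH stays locked in its hydrogen bond to the ketone; the acetal protects the future flavonol 8-OH orthogonally to benzyl.

Step 3
Reactants: 3 1-[4-(benzyloxy)-2-hydroxy-3-(methoxymethoxy)phenyl]ethan-1-one; 4 3,4-bis(benzyloxy)benzaldehyde
Product: 5 (E)-1-[4-(benzyloxy)-2-hydroxy-3-(methoxymethoxy)phenyl]-3-[3,4-bis(benzyloxy)phenyl]prop-2-en-1-one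
Conditions: KOH (50% aq.), EtOH/THF, 25 °C
Reagents that add atoms: none
Why: Claisen–Schmidt condensation of the methyl ketone with the non-enolisable aldehyde should give the (E)-chalcone under thermodynamic control.

Step 4
Reactants: 5 (E)-1-[4-(benzyloxy)-2-hydroxy-3-(methoxymethoxy)phenyl]-3-[3,4-bis(benzyloxy)phenyl]prop-2-en-1-one
Product: 6 7-(benzyloxy)-2-[3,4-bis(benzyloxy)phenyl]-3-hydroxy-8-(methoxymethoxy)-4H-chromen-4-one
Conditions: H2O2 (30% aq.), NaOH (aq.), MeOH/THF, 0 °C to 25 °C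
Reagents that add atoms: hydrogen peroxide, OO
Why: Algar–Flynn–Oyamada reaction, in which alkaline peroxide epoxidises the enone, the 2-phenoxide closes the pyranone ring and the 3-hydroxyflavanone is oxidised in situ to the flavonol; the ketone ring carries only H at the second ortho position, so aurone formation should not compete.

Step 5
Reactants: 6 7-(benzyloxy)-2-[3,4-bis(benzyloxy)phenyl]-3-hydroxy-8-(methoxymethoxy)-4H-chromen-4-one
Product: 7 3,7-bis(benzyloxy)-2-[3,4-bis(benzyloxy)phenyl]-8-(methoxymethoxy)-4H-chromen-4-one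
Conditions: BnBr, K2CO3, DMF, 60 °C
Reagents that add atoms: benzyl bromide, BrCc1ccccc1
Why: Williamson etherification of the acidic enolic 3-OH, the only free hydroxyl, so that it cannot be acylated in step 11.

Step 6
Reactants: 7 3,7-bis(benzyloxy)-2-[3,4-bis(benzyloxy)phenyl]-8-(methoxymethoxy)-4H-chromen-4-one
Product: 8 3,7-bis(benzyloxy)-2-[3,4-bis(benzyloxy)phenyl]-8-hydroxy-4H-chromen-4-one
Conditions: HCl (3 M), MeOH/THF, 50 °C
Reagents that add atoms: none
Why: Acid-catalysed transacetalisation to methanol should remove the methoxymethyl group and free the 8-OH, while benzyl ethers and the flavonol are stable to dilute acid.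

Step 7
Reactants: 9 2,3,4-trihydroxybenzaldehyde
Product: 10 3,4-bis(benzyloxy)-2-hydroxybenzaldehyde
Conditions: BnBr (2.1 equiv), K2CO3 (2.1 equiv), DMF, 40 °C
Reagents that add atoms: benzyl bromide, BrCc1ccccc1
Why: Williamson etherification in which the 4-OH and 3-OH are alkylated and the 2-OH, hydrogen-bonded to the formyl group, should remain free.

Step 8
Reactants: 10 3,4-bis(benzyloxy)-2-hydroxybenzaldehyde
Product: 11 3,4-bis(benzyloxy)-2-[(tert-butyldimethylsilyl)oxy]benzaldehyde
Conditions: TBSCl, imidazole, DMF, 40 °C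
Reagents that add atoms: tert-butyldimethylsilyl chloride, CC(C)(C)[Si](C)(C)Cl
Why: O-silylation masks the phenol that will become O1 of the flavan, so that it survives the amine and acetic anhydride of step 9.

Step 9
Reactants: 8 3,7-bis(benzyloxy)-2-[3,4-bis(benzyloxy)phenyl]-8-hydroxy-4H-chromen-4-one; 11 3,4-bis(benzyloxy)-2-[(tert-butyldimethylsilyl)oxy]benzaldehyde
Product: 13 3,7-bis(benzyloxy)-2-[3,4-bis(benzyloxy)phenyl]-5-{[3,4-bis(benzyloxy)-2-(tert-butyldimethylsilyloxy)phenyl]methylidene}-4H-chromene-4,8(5H)-dione (para-quinone methide), via Mannich base 12 (not isolated)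
Conditions: piperidine, toluene, reflux with azeotropic removal of water; then Ac2O, 100 °C
Reagents that add atoms: none
Why: Mannich-type (Betti) condensation, the standard para-quinone methide synthesis: the piperidine-derived iminium ion of 11 should attack C5 of phenol 8, the only free position para to the 8-OH, and acetic anhydride then removes piperidine by elimination; the racemic centre of 12 is lost.

Step 10
Reactants: 13 the silyl-protected para-quinone methide
Product: 14 3,7-bis(benzyloxy)-2-[3,4-bis(benzyloxy)phenyl]-5-{[3,4-bis(benzyloxy)-2-hydroxyphenyl]methylidene}-4H-chromene-4,8(5H)-dione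
Conditions: Bu4NF, AcOH, THF, 0 °C
Reagents that add atoms: none
Why: Buffered fluoride desilylation should give the ortho-hydroxyphenyl para-quinone methide, a stable and well-known compound class in which the former 8-OH is a carbonyl and so cannot compete in the next acylation.

Step 11
Reactants: 14 the ortho-hydroxyphenyl para-quinone methide; 15 2-(benzyloxy)acetyl chloride
Product: 16 2-{[3,7-bis(benzyloxy)-2-[3,4-bis(benzyloxy)phenyl]-4,8-dioxo-4H-chromen-5(8H)-ylidene]methyl}-5,6-bis(benzyloxy)phenyl 2-(benzyloxy)acetate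
Conditions: pyridine, CH2Cl2, −20 °C
Reagents that add atoms: none
Why: O-Acylation of the phenol installs C2, C3 and O3 as an aryl glycolate ester; pyridine is too weak a base to enolise this ester, so no racemic background cyclisation is expected.

Step 12
Reactants: 16 the quinone methide aryl 2-(benzyloxy)acetate
Product: 17 (3R,4S)-3,7,8-tris(benzyloxy)-4-{3,7-bis(benzyloxy)-2-[3,4-bis(benzyloxy)phenyl]-8-hydroxy-4-oxo-4H-chromen-5-yl}chroman-2-one (3,4-trans)
Conditions: 1-[3,5-bis(trifluoromethyl)phenyl]-3-[3,3-dimethyl-1-{[tris(4-methoxyphenyl)-λ5-phosphanylidene]amino}butan-2-yl]thiourea (chiral bifunctional iminophosphorane base, 10 mol %; the enantiomer that gives (3R,4S)-17 is used), toluene, 4 Å molecular sieves, −30 °C to 0 °C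
Reagents that add atoms: none
Why: Proposed new method: the iminophosphorane base, with its thiourea bound to the ester carbonyl, should deprotonate C3 of the aryl benzyloxyacetate, and the ion-paired glycolate enolate should add through C3 to C4, the exocyclic δ-carbon of the para-quinone methide, re-aromatising flavonol ring A as its C8 phenoxide, which takes the proton back from the catalyst. The closest known reaction types are the chiral-base-catalysed enantioselective 1,6-additions of carbon acids (malonates, oxindoles, azlactones) to para-quinone methides and the enolate [4+2] annulations of ortho-hydroxyphenyl para-quinone methides that give 3,4-dihydrocoumarins; new is a simple α-alkoxy aryl ester as the carbon acid, cyclising with its ester link intact. Ring C of the flavan is closed at the lactone level by the C3–C4 bond in a 6-(enolexo)-exo-trig mode, the C4=C5 bond of the quinone methide being exocyclic to the new ring. C4 (S) is set by the catalyst, which has to shield one face of the planar methide carbon, and C3 (R) is set under thermodynamic control, because the lactone α-hydrogen exchanges under the basic conditions and the 3,4-trans isomer is the more stable one. The step needs enantioface selectivity at C4 and C-alkylation through a six-membered transition state; the substrate secures the latter by the two-atom O1–C2 tether on the ortho position of ring A (no other ring size is within reach) and helps the former by the O3-chelated enolate and by the peri carbonyl of the flavonol, which fixes the methide geometry.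

Step 13
Reactants: 17 the (3R,4S)-lactone
Product: 18 (3R,4S)-3,7,8-tris(benzyloxy)-4-{3,7-bis(benzyloxy)-2-[3,4-bis(benzyloxy)phenyl]-8-hydroxy-4-oxo-4H-chromen-5-yl}chroman-2-ol (both C2 epimers)
Conditions: iBu2AlH (2.2 equiv), CH2Cl2, −78 °C
Reagents that add atoms: none
Why: Partial reduction of the aryl lactone, by far the most electrophilic carbonyl, should stop at the aluminium hemiacetal at −78 °C, leaving the vinylogous-ester carbonyl of the chromone; the C2 configuration of the lactol is irrelevant and C3 and C4 are untouched.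

Step 14
Reactants: 18 the lactol; 19 1,2-bis(benzyloxy)benzene
Product: 20 3,7-bis(benzyloxy)-2-[3,4-bis(benzyloxy)phenyl]-5-{(2R,3R,4S)-3,7,8-tris(benzyloxy)-2-[3,4-bis(benzyloxy)phenyl]chroman-4-yl}-8-hydroxy-4H-chromen-4-one (2,3-cis-3,4-trans)
Conditions: BF3·OEt2, 19 (3 equiv), CH2Cl2, 4 Å molecular sieves, −78 °C to −40 °C
Reagents that add atoms: none
Why: Friedel–Crafts C-arylation of the cyclic oxocarbenium ion from 18, in which the arene reacts para to one benzyloxy group and should enter pseudo-axially on the half-chair that keeps 3-OBn and the C4 aryl pseudo-equatorial, anti to the axial C3–H, placing the new aryl cis to the C3 oxygen (2R), the known 1,2-cis preference of 2-alkoxy six-membered oxocarbenium ions under kinetic control.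

Step 15
Reactants: 20 the nonabenzyl ether
Product: 21 2-(3,4-dihydroxyphenyl)-5-[(2R,3R,4S)-2-(3,4-dihydroxyphenyl)-3,7,8-trihydroxychroman-4-yl]-3,7,8-trihydroxy-4H-chromen-4-one (CNP0395591.1)
Conditions: H2 (1 atm), Pd(OH)2/C, THF/MeOH, 25 °C
Reagents that add atoms: none
Why: Hydrogenolysis should remove all nine benzyl ethers under conditions that leave the cyclic benzylic C2–O1 ether of flavan-3-ols and the flavonol C2=C3 bond intact; no stereocentre is affected.

**Compound list**

1 | 1-(2,3,4-trihydroxyphenyl)ethan-1-one | CC(=O)c1ccc(O)c(O)c1O | starting material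
2 | 1-[4-(benzyloxy)-2,3-dihydroxyphenyl]ethan-1-one | CC(=O)c1ccc(OCc2ccccc2)c(O)c1O | intermediate
3 | 1-[4-(benzyloxy)-2-hydroxy-3-(methoxymethoxy)phenyl]ethan-1-one | CC(=O)c1ccc(OCc2ccccc2)c(OCOC)c1O | intermediate
4 | 3,4-bis(benzyloxy)benzaldehyde | O=Cc1ccc(OCc2ccccc2)c(OCc2ccccc2)c1 | starting material
5 | (E)-1-[4-(benzyloxy)-2-hydroxy-3-(methoxymethoxy)phenyl]-3-[3,4-bis(benzyloxy)phenyl]prop-2-en-1-one | O=C(/C=C/c1ccc(OCc2ccccc2)c(OCc2ccccc2)c1)c1ccc(OCc2ccccc2)c(OCOC)c1O | intermediate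
6 | 7-(benzyloxy)-2-[3,4-bis(benzyloxy)phenyl]-3-hydroxy-8-(methoxymethoxy)-4H-chromen-4-one | O=c1c(O)c(-c2ccc(OCc3ccccc3)c(OCc3ccccc3)c2)oc2c(OCOC)c(OCc3ccccc3)ccc12 | intermediate
7 | 3,7-bis(benzyloxy)-2-[3,4-bis(benzyloxy)phenyl]-8-(methoxymethoxy)-4H-chromen-4-one | O=c1c(OCc2ccccc2)c(-c2ccc(OCc3ccccc3)c(OCc3ccccc3)c2)oc2c(OCOC)c(OCc3ccccc3)ccc12 | intermediate
8 | 3,7-bis(benzyloxy)-2-[3,4-bis(benzyloxy)phenyl]-8-hydroxy-4H-chromen-4-one | O=c1c(OCc2ccccc2)c(-c2ccc(OCc3ccccc3)c(OCc3ccccc3)c2)oc2c(O)c(OCc3ccccc3)ccc12 | intermediate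
9 | 2,3,4-trihydroxybenzaldehyde | O=Cc1ccc(O)c(O)c1O | starting material
10 | 3,4-bis(benzyloxy)-2-hydroxybenzaldehyde | O=Cc1ccc(OCc2ccccc2)c(OCc2ccccc2)c1O | intermediate
11 | 3,4-bis(benzyloxy)-2-[(tert-butyldimethylsilyl)oxy]benzaldehyde | O=Cc1ccc(OCc2ccccc2)c(OCc2ccccc2)c1O[Si](C)(C)C(C)(C)C | intermediate
12 | 3,7-bis(benzyloxy)-2-[3,4-bis(benzyloxy)phenyl]-5-{[3,4-bis(benzyloxy)-2-(tert-butyldimethylsilyloxy)phenyl](piperidin-1-yl)methyl}-8-hydroxy-4H-chromen-4-one (racemic Mannich base) | O=c1c(OCc2ccccc2)c(-c2ccc(OCc3ccccc3)c(OCc3ccccc3)c2)oc2c(O)c(OCc3ccccc3)cc(C(N3CCCCC3)c3ccc(OCc4ccccc4)c(OCc4ccccc4)c3O[Si](C)(C)C(C)(C)C)c12 | intermediate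
13 | 3,7-bis(benzyloxy)-2-[3,4-bis(benzyloxy)phenyl]-5-{[3,4-bis(benzyloxy)-2-(tert-butyldimethylsilyloxy)phenyl]methylidene}-4H-chromene-4,8(5H)-dione | O=C1C(OCc2ccccc2)=C(c2ccc(OCc3ccccc3)c(OCc3ccccc3)c2)OC2=C1C(=Cc1ccc(OCc3ccccc3)c(OCc3ccccc3)c1O[Si](C)(C)C(C)(C)C)C=C(OCc1ccccc1)C2=O | intermediate
14 | 3,7-bis(benzyloxy)-2-[3,4-bis(benzyloxy)phenyl]-5-{[3,4-bis(benzyloxy)-2-hydroxyphenyl]methylidene}-4H-chromene-4,8(5H)-dione | O=C1C(OCc2ccccc2)=C(c2ccc(OCc3ccccc3)c(OCc3ccccc3)c2)OC2=C1C(=Cc1ccc(OCc3ccccc3)c(OCc3ccccc3)c1O)C=C(OCc1ccccc1)C2=O | intermediate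
15 | 2-(benzyloxy)acetyl chloride | O=C(Cl)COCc1ccccc1 | starting material
16 | 2-{[3,7-bis(benzyloxy)-2-[3,4-bis(benzyloxy)phenyl]-4,8-dioxo-4H-chromen-5(8H)-ylidene]methyl}-5,6-bis(benzyloxy)phenyl 2-(benzyloxy)acetate | O=C1C(OCc2ccccc2)=C(c2ccc(OCc3ccccc3)c(OCc3ccccc3)c2)OC2=C1C(=Cc1ccc(OCc3ccccc3)c(OCc3ccccc3)c1OC(=O)COCc1ccccc1)C=C(OCc1ccccc1)C2=O | intermediate
17 | (3R,4S)-3,7,8-tris(benzyloxy)-4-{3,7-bis(benzyloxy)-2-[3,4-bis(benzyloxy)phenyl]-8-hydroxy-4-oxo-4H-chromen-5-yl}chroman-2-one | O=c1c(OCc2ccccc2)c(-c2ccc(OCc3ccccc3)c(OCc3ccccc3)c2)oc2c(O)c(OCc3ccccc3)cc([C@H]3c4ccc(OCc5ccccc5)c(OCc5ccccc5)c4OC(=O)[C@@H]3OCc3ccccc3)c12 | intermediate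
18 | (3R,4S)-3,7,8-tris(benzyloxy)-4-{3,7-bis(benzyloxy)-2-[3,4-bis(benzyloxy)phenyl]-8-hydroxy-4-oxo-4H-chromen-5-yl}chroman-2-ol (C2 epimers) | O=c1c(OCc2ccccc2)c(-c2ccc(OCc3ccccc3)c(OCc3ccccc3)c2)oc2c(O)c(OCc3ccccc3)cc([C@H]3c4ccc(OCc5ccccc5)c(OCc5ccccc5)c4OC(O)[C@@H]3OCc3ccccc3)c12 | intermediate
19 | 1,2-bis(benzyloxy)benzene | c1ccc(OCc2ccccc2)c(OCc2ccccc2)c1 | starting material
20 | 3,7-bis(benzyloxy)-2-[3,4-bis(benzyloxy)phenyl]-5-{(2R,3R,4S)-3,7,8-tris(benzyloxy)-2-[3,4-bis(benzyloxy)phenyl]chroman-4-yl}-8-hydroxy-4H-chromen-4-one | O=c1c(OCc2ccccc2)c(-c2ccc(OCc3ccccc3)c(OCc3ccccc3)c2)oc2c(O)c(OCc3ccccc3)cc([C@H]3c4ccc(OCc5ccccc5)c(OCc5ccccc5)c4O[C@H](c4ccc(OCc5ccccc5)c(OCc5ccccc5)c4)[C@@H]3OCc3ccccc3)c12 | intermediate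
21 | 2-(3,4-dihydroxyphenyl)-5-[(2R,3R,4S)-2-(3,4-dihydroxyphenyl)-3,7,8-trihydroxychroman-4-yl]-3,7,8-trihydroxy-4H-chromen-4-one | O=c1c(O)c(-c2ccc(O)c(O)c2)oc2c(O)c(O)cc([C@H]3c4ccc(O)c(O)c4O[C@H](c4ccc(O)c(O)c4)[C@@H]3O)c12 | target

**Step count and risks**

Total step count: 15. Longest linear sequence: 13 steps (steps 1–6 and 9–15, from gallacetophenone 1); steps 7–8 form the side branch.

Steps most likely to fail:

1. Step 12 (Proposed new method). Enolisation of the weakly acidic aryl ester may be too slow, the enolate may fragment to a ketene and aryloxide, or the facial selectivity at C4 may be low. Fallback with known chemistry, setting out from 14 and returning at 17: benzyloxyacetic acid is activated with pivaloyl chloride and iPr2NEt as 2-(benzyloxy)acetic pivalic anhydride F1 and combined with 14 and the isothiourea catalyst (2S,3R)-3-isopropyl-2-phenyl-3,4-dihydro-2H-benzo[4,5]thiazolo[3,2-a]pyrimidine or its enantiomer. The derived ammonium enolate should add 1,6 to the quinone methide and the freed O1 phenoxide should lactonise (enolate-organocatalytic Michael addition–lactonisation, a known annulation of ortho-hydroxyphenyl para-quinone methides), with C3 equilibrating to trans under the amine base to give 17.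

2. Step 14. Facial selectivity at C2 may be poor, or the Lewis acid may epimerise C2 by reversible ring opening. Fallback setting out from 17 and returning at 20, placing the C2 oxygen by chelation control and closing O1–C2 with inversion:
 - Aminolysis of lactone 17 with MeNH(OMe)·HCl and iPrMgCl should give the N-methoxy-N-methylamide (2R,3S)-2-(benzyloxy)-3-[3,4-bis(benzyloxy)-2-hydroxyphenyl]-3-{3,7-bis(benzyloxy)-2-[3,4-bis(benzyloxy)phenyl]-8-hydroxy-4-oxo-4H-chromen-5-yl}-N-methoxy-N-methylpropanamide F2.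
 - [3,4-Bis(benzyloxy)phenyl]magnesium bromide should convert it to the aryl ketone (2R,3S)-2-(benzyloxy)-3-[3,4-bis(benzyloxy)-2-hydroxyphenyl]-3-{3,7-bis(benzyloxy)-2-[3,4-bis(benzyloxy)phenyl]-8-hydroxy-4-oxo-4H-chromen-5-yl}-1-[3,4-bis(benzyloxy)phenyl]propan-1-one F3.
 - Chelation-controlled reduction of the α-benzyloxy ketone with Zn(BH4)2 should give the anti alcohol (1S,2R,3S)-2-(benzyloxy)-3-[3,4-bis(benzyloxy)-2-hydroxyphenyl]-3-{3,7-bis(benzyloxy)-2-[3,4-bis(benzyloxy)phenyl]-8-hydroxy-4-oxo-4H-chromen-5-yl}-1-[3,4-bis(benzyloxy)phenyl]propan-1-ol F4.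
 - Intramolecular Mitsunobu etherification (PPh3, diisopropyl azodicarboxylate) by the O1 phenol, with inversion at C2, should give the 2,3-cis flavan 20.

3. Step 9. The C–C bond has to form at C5 of the flavonol, peri to the carbonyl, and hot piperidine may open the pyranone ring. Fallback setting out from 8 and 11 and returning at 13, under acidic conditions without amine: three-component α-sulfonylalkylation of phenol 8 with aldehyde 11 and sodium 4-methylbenzenesulfinate in formic acid (Friedel–Crafts hydroxyalkylation, ionisation and sulfinate capture) should give the sulfone 3,7-bis(benzyloxy)-2-[3,4-bis(benzyloxy)phenyl]-5-{[3,4-bis(benzyloxy)-2-(tert-butyldimethylsilyloxy)phenyl](4-methylbenzenesulfonyl)methyl}-8-hydroxy-4H-chromen-4-one F5. Brief treatment with aqueous K2CO3 in CH2Cl2 should then eliminate sulfinate to give quinone methide 13.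

**Further compounds**

F1 | step 12 | 2-(benzyloxy)acetic pivalic anhydride | CC(C)(C)C(=O)OC(=O)COCc1ccccc1
F2 | step 14 | (2R,3S)-2-(benzyloxy)-3-[3,4-bis(benzyloxy)-2-hydroxyphenyl]-3-{3,7-bis(benzyloxy)-2-[3,4-bis(benzyloxy)phenyl]-8-hydroxy-4-oxo-4H-chromen-5-yl}-N-methoxy-N-methylpropanamide | O=c1c(OCc2ccccc2)c(-c2ccc(OCc3ccccc3)c(OCc3ccccc3)c2)oc2c(O)c(OCc3ccccc3)cc([C@@H](c3ccc(OCc4ccccc4)c(OCc4ccccc4)c3O)[C@@H](OCc3ccccc3)C(=O)N(C)OC)c12
F3 | step 14 | (2R,3S)-2-(benzyloxy)-3-[3,4-bis(benzyloxy)-2-hydroxyphenyl]-3-{3,7-bis(benzyloxy)-2-[3,4-bis(benzyloxy)phenyl]-8-hydroxy-4-oxo-4H-chromen-5-yl}-1-[3,4-bis(benzyloxy)phenyl]propan-1-one | O=c1c(OCc2ccccc2)c(-c2ccc(OCc3ccccc3)c(OCc3ccccc3)c2)oc2c(O)c(OCc3ccccc3)cc([C@@H](c3ccc(OCc4ccccc4)c(OCc4ccccc4)c3O)[C@@H](OCc3ccccc3)C(=O)c3ccc(OCc4ccccc4)c(OCc4ccccc4)c3)c12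
F4 | step 14 | (1S,2R,3S)-2-(benzyloxy)-3-[3,4-bis(benzyloxy)-2-hydroxyphenyl]-3-{3,7-bis(benzyloxy)-2-[3,4-bis(benzyloxy)phenyl]-8-hydroxy-4-oxo-4H-chromen-5-yl}-1-[3,4-bis(benzyloxy)phenyl]propan-1-ol | O=c1c(OCc2ccccc2)c(-c2ccc(OCc3ccccc3)c(OCc3ccccc3)c2)oc2c(O)c(OCc3ccccc3)cc([C@@H](c3ccc(OCc4ccccc4)c(OCc4ccccc4)c3O)[C@@H](OCc3ccccc3)[C@@H](O)c3ccc(OCc4ccccc4)c(OCc4ccccc4)c3)c12
F5 | step 9 | 3,7-bis(benzyloxy)-2-[3,4-bis(benzyloxy)phenyl]-5-{[3,4-bis(benzyloxy)-2-(tert-butyldimethylsilyloxy)phenyl](4-methylbenzenesulfonyl)methyl}-8-hydroxy-4H-chromen-4-one (racemic) | O=c1c(OCc2ccccc2)c(-c2ccc(OCc3ccccc3)c(OCc3ccccc3)c2)oc2c(O)c(OCc3ccccc3)cc(C(c3ccc(OCc4ccccc4)c(OCc4ccccc4)c3O[Si](C)(C)C(C)(C)C)S(=O)(=O)c3ccc(C)cc3)c12
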